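3 questions stand on this flask, and 2 earlier runs stand behind them.

| flask | substrate | second nucleophile | gas | remark | time |
|---|---|---|---|---|---|
| violet | 5 mM | 1.1 equiv | 2.9 mM (held) | run made earlier |  |
| red | 20 mM | 1.1 equiv | 2.9 mM (held) | run made earlier |  |
| flask | 10 mM | 1.10 equiv | 2.9 mM (held) |  | 6.0 min |

- violet (time / min: other capture product / %, target / %): 0.667: 16.8, 15.2; 2.00: 19.8, 9.1; 3.00: 19.2, 5.5; 5.00: 19.1, 1.3; 8.00: 18.1, 0
- red (time / min: other capture product / %, target / %): 1.33: 42.3, 3.8; 3.00: 43.1, 0.7; 4.00: 43.9, 0; 6.00: 41.7, 0; 8.00: 42.1, 0.8

(each reading ± 1 percentage point)

- at the start none of the gas is in solution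

- share of other capture product in other capture product plus target at 1.2 s
- share of other capture product in other capture product plus target at 20 s
- share of other capture product in other capture product plus target at 6.0 min

I take the target to come from dissolved gas and the other capture product from second nucleophile, the two competing for one thing. In this flask, second nucleophile charged over gas at saturation is 3.79. I call this ratio the capture number. It counts second nucleophile as charged against gas at saturation.

The violet run has a capture number of 1.90. Its first readings give other capture product over target as 1.11. That is 0.583 per unit of capture number, a reading of a selectivity factor, with its scatter. For this flask I reckon a ratio of 2.21, so a share of 68.9% at 20 s, an estimate carried over from the violet reading at 0.667 min.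

Is one number enough? No, since it holds no time. Gas starts at none in solution, so at 1.2 s I expect a share near 100 percent. In the violet run, target falls from 15.2% to 1.3% by 5.00 min, so at 6.0 min I expect a share near 100 percent in this flask too.

The forecast says 95%, 75% and 99%. At 20 s it stands 6.1 percentage points above mine. Its ground for the start: “The gas starts at zero, so the first seconds should give almost only the other product”.

The flask gives 92.4%, 72.9% and 99.8%, and the forecast holds within its margins.

    substrate → intermediate (k = 0.0450 /s)
    first nucleophile + intermediate → target (k = 19000 /M/s)
    second nucleophile + intermediate → other capture product (k = 10000 /M/s)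
    intermediate → solvolysis product (k = 84.0 /s)
    second nucleophile + target → over-reaction product (k = 8.00 /M/s)
    gas ⇌ first nucleophile, rate k6*(csat - [first nucleophile]) (kL = 0.320 /s)
    second nucleophile ⇌ dormant form (K = 1.50, k = 0.0380 /s)

At 20 s this flask's ratio is 2.68, or 0.707 per unit of capture number. The neighbour with 17 mM of substrate has a capture number of 6.45, which gives 82.0% at 20 s; it shows 83.8%. In this flask, gas transfer has half of its turnover up to 6.0 min behind it at 0.107 min, and the step from intermediate to solvolysis product at 0.288 min. Second nucleophile turns target into over-reaction product, which stands at 8.48% at 0.600 min and 25.1% at 6.00 min, while target stands at 0.0583% at 6.00 min.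

All runs are calculated on assumed constants, and the scatter is random.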